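**Retrosynthetic overview**

1. The 15-acetate and the 13E alkene come from a terminal alkyne (C13≡C14) by syn-carboalumination and hydroxymethylation, with the 2,3-diol carried as an acetonide.
2. The C9–C11 bond, the C9 stereocentre and the C7=C8 alkene come from a tandem [2,3]-Wittig / anionic oxy-Cope relay of a C9 allyl ether, which is the key step.
3. The cis-2,3-diol comes from OsO4 dihydroxylation of a ring A C2=C3 alkene on the face opposite the C4 and C10 axial methyls.
4. Ring A is formed second, by proton-initiated cation–alkyne cyclization of a 6-methyl-6-propargylcarvone, in which the isopropenyl carbon becomes C4.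
5. Ring B and C5 are bought as (S)-(+)-carvone, and the C10 quaternary centre is set by α′-methylation followed by propargylation anti to isopropenyl.

Assumption: the target is read as the ent-labdane (2S,3R,5S,9R,10S,13E)-2,3-dihydroxylabda-7,13-dien-15-yl acetate, and labdane numbering (C1–C20) is used for all bicyclic compounds.

**Route**

Step 1
Reactants: 1 (S)-(+)-carvone
Product: 3 (5S,6RS)-2,6-dimethyl-5-(prop-1-en-2-yl)cyclohex-2-en-1-one (6-methylcarvone; C6 epimers), via lithium enolate 2 (not isolated)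
Conditions: LiN(i-Pr)2, THF, −78 °C; CH3I, −78 → 0 °C
Reagents that add atoms: iodomethane CI
Why: Kinetic α′-deprotonation gives the cross-conjugated dienolate and enolate C-methylation installs the future C20 methyl, the new centre being an epimer mixture that is erased when it is enolized again in step 2.

Step 2
Reactants: 3 6-methylcarvone
Product: 5 (5R,6R)-2,6-dimethyl-5-(prop-1-en-2-yl)-6-(prop-2-yn-1-yl)cyclohex-2-en-1-one, via lithium enolate 4 (not isolated)
Conditions: LiN(i-Pr)2, THF, −78 °C; propargyl bromide, N,N′-dimethylpropyleneurea, −78 → −20 °C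
Reagents that add atoms: propargyl bromide (3-bromoprop-1-yne) C#CCBr
Why: Enolate alkylation of the re-formed tetrasubstituted enolate occurs anti to the bought isopropenyl-bearing stereocentre (1,2-induction), fixing the quaternary C10 centre with the propargyl arm trans to isopropenyl.

Step 3
Reactants: 5 (5R,6R)-2,6-dimethyl-5-(prop-1-en-2-yl)-6-(prop-2-yn-1-yl)cyclohex-2-en-1-one
Product: 6 (5R,10R)-9-oxo-11,12,13,14,15,16-hexanorlabda-2,7-dien-2-yl trifluoromethanesulfonate
Conditions: CF3SO3H (2.5 equiv), CH2Cl2, −78 → −40 °C; then 2,6-lutidine, aq. NaHCO3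
Reagents that add atoms: trifluoromethanesulfonic acid OS(=O)(=O)C(F)(F)F
Why: Markovnikov protonation of the isopropenyl group gives a tertiary cation that is captured 6-endo by the terminal alkyne carbon (cation–alkyne cyclization) and triflate traps the ring vinyl cation at C2, so ring A closes with the C4 gem-dimethyl group, no new stereocentre forms and the trans ring fusion follows from step 2.

Step 4
Reactants: 6 (5R,10R)-9-oxo-11,12,13,14,15,16-hexanorlabda-2,7-dien-2-yl trifluoromethanesulfonate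
Product: 7 (5R,10R)-11,12,13,14,15,16-hexanorlabda-2,7-dien-9-one
Conditions: Pd(OAc)2 (5 mol %), PPh3, HCO2H, n-Bu3N, DMF, 60 °C
Reagents that add atoms: none
Why: Palladium-catalysed formate reduction of the enol triflate (oxidative addition to zerovalent palladium, decarboxylation of formate, reductive elimination) replaces the triflate by hydrogen without touching the enone.

Step 5
Reactants: 7 (5R,10R)-11,12,13,14,15,16-hexanorlabda-2,7-dien-9-one
Product: 8 (2S,3R,5R,10R)-2,3-dihydroxy-11,12,13,14,15,16-hexanorlabd-7-en-9-one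
Conditions: OsO4 (2 mol %), N-methylmorpholine N-oxide, acetone–H2O 5:1, 23 °C
Reagents that add atoms: N-methylmorpholine N-oxide C[N+]1([O-])CCOCC1; water O
Why: Upjohn dihydroxylation attacks the electron-rich C2=C3 bond rather than the enone and does so from the face opposite the two syn-axial methyls at C4 and C10, giving the cis-(2S,3R)-diol.

Step 6
Reactants: 8 (2S,3R,5R,10R)-2,3-dihydroxy-11,12,13,14,15,16-hexanorlabd-7-en-9-one
Product: 9 (2S,3R,5R,10R)-2,3-(isopropylidenedioxy)-11,12,13,14,15,16-hexanorlabd-7-en-9-one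
Conditions: 2,2-dimethoxypropane, pyridinium p-toluenesulfonate (cat.), acetone, 23 °C
Reagents that add atoms: 2,2-dimethoxypropane COC(C)(C)OC
Why: Acid-catalysed transketalization protects the cis-diol as its acetonide for the basic and organometallic steps that follow.

Step 7
Reactants: 9 (2S,3R,5R,10R)-2,3-(isopropylidenedioxy)-11,12,13,14,15,16-hexanorlabd-7-en-9-one
Product: 10 (2S,3R,5R,9R,10R)-2,3-(isopropylidenedioxy)-11,12,13,14,15,16-hexanorlabd-7-en-9-ol
Conditions: NaBH4, CeCl3·7H2O, CH3OH, −40 °C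
Reagents that add atoms: none
Why: Luche 1,2-reduction delivers hydride to the enone carbonyl from the face anti to the axial C10 methyl, so the new C9 hydroxyl is equatorial and cis to that methyl.

Step 8
Reactants: 10 (2S,3R,5R,9R,10R)-2,3-(isopropylidenedioxy)-11,12,13,14,15,16-hexanorlabd-7-en-9-ol
Product: 12 (2S,3R,5R,9R,10R)-9-(allyloxy)-2,3-(isopropylidenedioxy)-11,12,13,14,15,16-hexanorlabd-7-ene, via sodium alkoxide 11 (not isolated)
Conditions: NaH, THF–DMF, 0 °C; allyl bromide, n-Bu4NI (cat.), 0 → 40 °C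
Reagents that add atoms: allyl bromide C=CCBr
Why: Williamson etherification of the alkoxide gives the bis-allylic ether with the C9 configuration unchanged.

Step 9
Reactants: 12 (2S,3R,5R,9R,10R)-9-(allyloxy)-2,3-(isopropylidenedioxy)-11,12,13,14,15,16-hexanorlabd-7-ene
Product: 14 (2S,3R,5S,9R,10S)-2,3-(isopropylidenedioxy)-14,15,16-trinorlabd-7-en-13-al, via potassium 1,5-dien-3-olate 13 (not isolated)
Conditions: KH, 18-crown-6, THF, 0 → 45 °C; then sat. aq. NH4Cl
Reagents that add atoms: none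
Why: Deprotonation at the O–CH2 of the allyl group triggers a [2,3]-Wittig rearrangement onto C7 to give 13, whose anionic oxy-Cope ([3,3]) rearrangement returns the chain to C9; both sigmatropic shifts are suprafacial, so the C9–C11 bond forms on the face that carried the C9 oxygen (9R), the C7=C8 alkene is restored and the chain ends as the C13 aldehyde.

Step 10
Reactants: 14 (2S,3R,5S,9R,10S)-2,3-(isopropylidenedioxy)-14,15,16-trinorlabd-7-en-13-al
Product: 15 (2S,3R,5S,9R,10S)-2,3-(isopropylidenedioxy)-15,16-dinorlabd-7-en-13-yne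
Conditions: dimethyl (1-diazo-2-oxopropyl)phosphonate, K2CO3, CH3OH, 0 → 23 °C
Reagents that add atoms: dimethyl (1-diazo-2-oxopropyl)phosphonate CC(=O)C(=[N+]=[N-])P(=O)(OC)OC
Why: Ohira–Bestmann (Seyferth–Gilbert) homologation converts the aldehyde into the terminal C13≡C14 alkyne under mild base that leaves the acetonide and the remote stereocentres alone.

Step 11
Reactants: 15 (2S,3R,5S,9R,10S)-2,3-(isopropylidenedioxy)-15,16-dinorlabd-7-en-13-yne
Product: 18 (2S,3R,5S,9R,10S,13E)-2,3-(isopropylidenedioxy)labda-7,13-dien-15-ol, via alkenyldimethylalane 16 (not isolated), via lithium alanate 17 (not isolated)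
Conditions: Al(CH3)3, (C5H5)2ZrCl2 (20 mol %), H2O (1 equiv), CH2Cl2, −20 °C; volatiles removed; n-C4H9Li, THF, −78 °C; (CH2O)n, −78 → 23 °C; aq. KNaC4H4O6
Reagents that add atoms: trimethylaluminium C[Al](C)C; formaldehyde (as paraformaldehyde) C=O
Why: Zirconium-catalysed syn-carboalumination (Negishi) places CH3 on C13 and aluminium on C14 with full regio- and cis-selectivity, and hydroxymethylation of the alanate with formaldehyde retains the geometry, giving the 13E allylic alcohol.

Step 12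
Reactants: 18 (2S,3R,5S,9R,10S,13E)-2,3-(isopropylidenedioxy)labda-7,13-dien-15-ol
Product: 19 (2S,3R,5S,9R,10S,13E)-2,3-(isopropylidenedioxy)labda-7,13-dien-15-yl acetate
Conditions: Ac2O, pyridine, 4-(dimethylamino)pyridine (cat.), CH2Cl2, 0 → 23 °C
Reagents that add atoms: acetic anhydride CC(=O)OC(C)=O
Why: Nucleophile-catalysed acylation of the primary allylic alcohol gives the C15 acetate.

Step 13
Reactants: 19 (2S,3R,5S,9R,10S,13E)-2,3-(isopropylidenedioxy)labda-7,13-dien-15-yl acetate
Product: 20 (2S,3R,5S,9R,10S,13E)-2,3-dihydroxylabda-7,13-dien-15-yl acetate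
Conditions: AcOH–H2O 4:1, 40 °C
Reagents that add atoms: none
Why: Mild acid-catalysed acetal hydrolysis removes the acetonide while the primary allylic acetate, both trisubstituted alkenes and all stereocentres stay intact.

**Compound list**

1 | (S)-(+)-carvone, (5S)-2-methyl-5-(prop-1-en-2-yl)cyclohex-2-en-1-one | CC1=CC[C@@H](CC1=O)C(C)=C | starting material
2 | lithium enolate of 1 (cross-conjugated α′-dienolate) | CC1=CC[C@H](C(C)=C)C=C1[O-].[Li+] | intermediate
3 | 6-methylcarvone, (5S,6RS)-2,6-dimethyl-5-(prop-1-en-2-yl)cyclohex-2-en-1-one (C6 epimer mixture) | CC1=CC[C@H](C(C)=C)C(C)C1=O | intermediate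
4 | lithium enolate of 3 | CC1=CC[C@H](C(C)=C)C(C)=C1[O-].[Li+] | intermediate
5 | (5R,6R)-2,6-dimethyl-5-(prop-1-en-2-yl)-6-(prop-2-yn-1-yl)cyclohex-2-en-1-one (propargyl trans to isopropenyl) | O=C1C(C)=CC[C@H](C(C)=C)[C@@]1(C)CC#C | intermediate
6 | (5R,10R)-9-oxo-11,12,13,14,15,16-hexanorlabda-2,7-dien-2-yl trifluoromethanesulfonate (trans-fused) | O=C1C(C)=CC[C@@H]2C(C)(C)C=C(OS(=O)(=O)C(F)(F)F)C[C@@]12C | intermediate
7 | (5R,10R)-11,12,13,14,15,16-hexanorlabda-2,7-dien-9-one (trans-fused) | O=C1C(C)=CC[C@@H]2C(C)(C)C=CC[C@@]12C | intermediate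
8 | (2S,3R,5R,10R)-2,3-dihydroxy-11,12,13,14,15,16-hexanorlabd-7-en-9-one (cis-diol anti to the C10 methyl) | O=C1C(C)=CC[C@@H]2C(C)(C)[C@@H](O)[C@@H](O)C[C@@]12C | intermediate
9 | (2S,3R,5R,10R)-2,3-(isopropylidenedioxy)-11,12,13,14,15,16-hexanorlabd-7-en-9-one | O=C1C(C)=CC[C@@H]2C(C)(C)[C@H]3OC(C)(C)O[C@H]3C[C@@]12C | intermediate
10 | (2S,3R,5R,9R,10R)-2,3-(isopropylidenedioxy)-11,12,13,14,15,16-hexanorlabd-7-en-9-ol (9-OH cis to the C10 methyl) | O[C@@H]1C(C)=CC[C@@H]2C(C)(C)[C@H]3OC(C)(C)O[C@H]3C[C@@]12C | intermediate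
11 | sodium alkoxide of 10 | [Na+].[O-][C@@H]1C(C)=CC[C@@H]2C(C)(C)[C@H]3OC(C)(C)O[C@H]3C[C@@]12C | intermediate
12 | (2S,3R,5R,9R,10R)-9-(allyloxy)-2,3-(isopropylidenedioxy)-11,12,13,14,15,16-hexanorlabd-7-ene | C=CCO[C@@H]1C(C)=CC[C@@H]2C(C)(C)[C@H]3OC(C)(C)O[C@H]3C[C@@]12C | intermediate
13 | potassium alkoxide of 7-(1-hydroxyprop-2-en-1-yl)-2,3-(isopropylidenedioxy)-11,12,13,14,15,16-hexanorlabd-8-ene (C7 substituent cis to the C10 methyl; carbinol centre unassigned) | C1=C(C)[C@H](C([O-])C=C)C[C@@H]2C(C)(C)[C@H]3OC(C)(C)O[C@H]3C[C@@]12C.[K+] | intermediate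
14 | (2S,3R,5S,9R,10S)-2,3-(isopropylidenedioxy)-14,15,16-trinorlabd-7-en-13-al | O=CCC[C@@H]1C(C)=CC[C@@H]2C(C)(C)[C@H]3OC(C)(C)O[C@H]3C[C@@]12C | intermediate
15 | (2S,3R,5S,9R,10S)-2,3-(isopropylidenedioxy)-15,16-dinorlabd-7-en-13-yne | C#CCC[C@@H]1C(C)=CC[C@@H]2C(C)(C)[C@H]3OC(C)(C)O[C@H]3C[C@@]12C | intermediate
16 | dimethyl[(13E)-2,3-(isopropylidenedioxy)-15-norlabda-7,13-dien-14-yl]alane | C[Al](C)/C=C(\C)CC[C@@H]1C(C)=CC[C@@H]2C(C)(C)[C@H]3OC(C)(C)O[C@H]3C[C@@]12C | intermediate
17 | lithium butyl(dimethyl)[(13E)-2,3-(isopropylidenedioxy)-15-norlabda-7,13-dien-14-yl]alanate | [Li+].CCCC[Al-](C)(C)/C=C(\C)CC[C@@H]1C(C)=CC[C@@H]2C(C)(C)[C@H]3OC(C)(C)O[C@H]3C[C@@]12C | intermediate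
18 | (2S,3R,5S,9R,10S,13E)-2,3-(isopropylidenedioxy)labda-7,13-dien-15-ol | OC/C=C(\C)CC[C@@H]1C(C)=CC[C@@H]2C(C)(C)[C@H]3OC(C)(C)O[C@H]3C[C@@]12C | intermediate
19 | (2S,3R,5S,9R,10S,13E)-2,3-(isopropylidenedioxy)labda-7,13-dien-15-yl acetate | CC(=O)OC/C=C(\C)CC[C@@H]1C(C)=CC[C@@H]2C(C)(C)[C@H]3OC(C)(C)O[C@H]3C[C@@]12C | intermediate
20 | (2S,3R,5S,9R,10S,13E)-2,3-dihydroxylabda-7,13-dien-15-yl acetate | CC(=O)OC/C=C(\C)CC[C@@H]1C(C)=CC[C@@H]2C(C)(C)[C@@H](O)[C@@H](O)C[C@@]12C | target

**Step count and risks**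

Total step count: 13. Longest linear sequence: 13 steps (1 → 20). C5 is bought in (S)-carvone and controls C10 (step 2), C2 and C3 (step 5) and C9 (steps 7 to 9).

Steps most likely to fail:

Step 3. The tertiary cation may lose a proton or undergo a hydride shift faster than the weakly nucleophilic terminal alkyne closes the ring, or the alkyne may simply add the acid. The fallback sets out from 3 and comes back at 7. Compound 3 is alkylated instead with 3-bromo-1-(trimethylsilyl)prop-1-yne (LiN(i-Pr)2, THF, −78 °C) to give the silylalkyne ketone F1. Semi-hydrogenation (H2, Pd/CaCO3 poisoned with Pb(OAc)2, quinoline) gives the (Z)-vinylsilane ketone F2. CF3CO2H in CH2Cl2 at 0 °C then closes ring A by a vinylsilane-terminated cyclization (ipso attack, β-silyl cation, loss of silicon), which gives 7 directly and needs neither triflate capture nor step 4.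

Step 9. The C9–O bond is equatorial in a rigid trans-decalin and C9 is flanked by the quaternary C10, so the relay may stall after the Wittig shift or divert to a [1,2]-shift. The fallback sets out from 9 and comes back at 15. [4-(Trimethylsilyl)but-3-yn-1-yl]lithium (from the iodide and t-C4H9Li, with CeCl3, THF, −78 °C) adds to the C9 carbonyl of 9 anti to the C10 methyl, and methyl chloroformate in the same flask gives the tertiary allylic carbonate F3. Pd(OAc)2/P(n-C4H9)3 and HCO2NH4 in dioxane at 100 °C then effect reductive allylic transposition: zerovalent palladium ionizes anti to the carbonate and delivers hydride from its own face to the more substituted allyl terminus. This gives the silylalkyne F4 with the C9–H bond anti to the C10 methyl and the C7=C8 alkene in place. K2CO3 in CH3OH removes the silyl group to give 15.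

Step 11. Al(CH3)3 can open the acetonide, and carbometalation may be incomplete. The fallback sets out from 15 and comes back at 18. Compound 15 is hydroxymethylated (n-C4H9Li, THF, −78 °C; (CH2O)n) to the propargylic alcohol F5. Alkoxide-directed trans-hydroalumination with NaAlH2(OCH2CH2OCH3)2 followed by I2 at −78 °C gives the (Z)-3-iodoallylic alcohol F6. (CH3)2CuLi in Et2O at 0 °C replaces iodine by methyl with retention to give 18, without exposing the acetonide to Al(CH3)3.

**Further compounds**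

F1 | step 3 | (5R,6R)-2,6-dimethyl-5-(prop-1-en-2-yl)-6-[3-(trimethylsilyl)prop-2-yn-1-yl]cyclohex-2-en-1-one | O=C1C(C)=CC[C@H](C(C)=C)[C@@]1(C)CC#C[Si](C)(C)C
F2 | step 3 | (5R,6R)-2,6-dimethyl-5-(prop-1-en-2-yl)-6-[(2Z)-3-(trimethylsilyl)prop-2-en-1-yl]cyclohex-2-en-1-one | O=C1C(C)=CC[C@H](C(C)=C)[C@@]1(C)C/C=C\[Si](C)(C)C
F3 | step 9 | 2,3-(isopropylidenedioxy)-14-(trimethylsilyl)-15,16-dinorlabd-7-en-13-yn-9-yl methyl carbonate (C9–O cis to the C10 methyl) | COC(=O)O[C@]1(CCC#C[Si](C)(C)C)C(C)=CC[C@@H]2C(C)(C)[C@H]3OC(C)(C)O[C@H]3C[C@@]12C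
F4 | step 9 | (2S,3R,5S,9R,10S)-2,3-(isopropylidenedioxy)-14-(trimethylsilyl)-15,16-dinorlabd-7-en-13-yne | C[Si](C)(C)C#CCC[C@@H]1C(C)=CC[C@@H]2C(C)(C)[C@H]3OC(C)(C)O[C@H]3C[C@@]12C
F5 | step 11 | (2S,3R,5S,9R,10S)-2,3-(isopropylidenedioxy)-16-norlabd-7-en-13-yn-15-ol | OCC#CCC[C@@H]1C(C)=CC[C@@H]2C(C)(C)[C@H]3OC(C)(C)O[C@H]3C[C@@]12C
F6 | step 11 | (13Z)-13-iodo-2,3-(isopropylidenedioxy)-16-norlabda-7,13-dien-15-ol | OC/C=C(\I)CC[C@@H]1C(C)=CC[C@@H]2C(C)(C)[C@H]3OC(C)(C)O[C@H]3C[C@@]12C
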